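**Retrosynthetic overview**
- The strategy rests on the ortho pair on the benzo ring of the 2H-chromene (ring atoms C4a, C5–C8, C8a): the acyl group on C6 and the free hydroxyl on C7, with the C5 methoxy beside C6 and only C8–H beside C7.
- The C6–C(=O) and C7–O bonds are disconnected together: the target comes from the 6,7-aryne of 5-methoxy-2,2-dimethyl-2H-chromene (released from its 7-trimethylsilyl 6-triflate) and 4-methoxyphenylacetic acid, by aryne insertion into the acid C–O bond.
- The silyl triflate comes from 5-methoxy-2,2-dimethyl-2H-chromen-6-ol by carbamate-directed C7 silylation and triflation; the phenol comes from the 6-carbaldehyde by Dakin oxidation; the aldehyde comes from 2,4-dihydroxybenzaldehyde and 3-methylbut-2-enal.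
- Ring order: both benzene rings are bought; the pyran ring (O1, C2, C3, C4, C4a, C8a) is the only ring formed, in step 1; the key step closes no ring.

Key step: step 7

Remark: the target has no stereocentre; chromene numbering (O1, C2, C3, C4, C4a, C5–C8, C8a) is used throughout.

**Route**

Step 1
Reactants: 1 2,4-dihydroxybenzaldehyde; 2 3-methylbut-2-enal
Product: 4 5-hydroxy-2,2-dimethyl-2H-chromene-6-carbaldehyde, via quinone methide 3 (not isolated)
Conditions: ethylenediammonium diacetate (10 mol %), xylene, reflux
Reagents that add atoms: none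
Why: Knoevenagel-type condensation of the enal at C3 of the resorcinol, the carbon flanked by both hydroxyls, gives quinone methide 3, which closes by oxa-6π electrocyclisation through the free 4-OH because the 2-OH is held in a hydrogen bond to the formyl group; this chromene annulation is established for 2,4-dihydroxybenzaldehyde.

Step 2
Reactants: 4 5-hydroxy-2,2-dimethyl-2H-chromene-6-carbaldehyde
Product: 5 5-methoxy-2,2-dimethyl-2H-chromene-6-carbaldehyde
Conditions: MeI, K2CO3, DMF, 40 °C
Reagents that add atoms: iodomethane, CI
Why: Williamson O-methylation of the only phenol, which as a hydrogen-bonded ortho-hydroxyaldehyde needs a polar solvent and mild warming, while nothing else in the molecule is alkylated under carbonate conditions.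

Step 3
Reactants: 5 5-methoxy-2,2-dimethyl-2H-chromene-6-carbaldehyde
Product: 7 5-methoxy-2,2-dimethyl-2H-chromen-6-ol, via aryl formate 6 (not isolated)
Conditions: 30% aq. H2O2, H2SO4 (cat.), MeOH, 0 °C to rt
Reagents that add atoms: hydrogen peroxide, OO
Why: Acid-catalysed Dakin oxidation (Baeyer–Villiger-type aryl migration in the hydroperoxide adduct) is favoured because the migrating carbon is ortho to the methoxy and para to the ring oxygen, formate 6 methanolyses in the same flask, and hydrogen peroxide without a peracid or metal catalyst should not epoxidise the C3=C4 alkene.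

Step 4
Reactants: 7 5-methoxy-2,2-dimethyl-2H-chromen-6-ol
Product: 8 5-methoxy-2,2-dimethyl-2H-chromen-6-yl N-isopropylcarbamate
Conditions: i-PrNCO, Et3N (cat.), CH2Cl2, rt
Reagents that add atoms: isopropyl isocyanate, CC(C)N=C=O
Why: Base-catalysed carbamoylation of the phenol by the isocyanate installs an N–H carbamate that is a strong ortho-directing group and can later be removed under mild base.

Step 5
Reactants: 8 5-methoxy-2,2-dimethyl-2H-chromen-6-yl N-isopropylcarbamate
Product: 12 5-methoxy-2,2-dimethyl-7-(trimethylsilyl)-2H-chromen-6-yl N-isopropylcarbamate, via N-silyl carbamate 9 (not isolated), via C7-aryllithium 10 (not isolated), via N-silyl C7-silyl carbamate 11 (not isolated)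
Conditions: TBSOTf, TMEDA, Et2O, 0 °C to rt; then n-BuLi, TMEDA, –78 °C; TMSCl, –78 °C to rt; aq. NaHSO4
Reagents that add atoms: chlorotrimethylsilane, C[Si](C)(C)Cl
Why: Directed ortho-metalation: after transient N-silylation to 9 the carbamate directs n-BuLi to C7, the only free position ortho to it since C5 carries the methoxy, aryllithium 10 is silylated to 11 at –78 °C before an anionic ortho-Fries shift can occur, and the acidic work-up removes the N-silyl group.

Step 6
Reactants: 12 5-methoxy-2,2-dimethyl-7-(trimethylsilyl)-2H-chromen-6-yl N-isopropylcarbamate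
Product: 14 5-methoxy-2,2-dimethyl-7-(trimethylsilyl)-2H-chromen-6-yl trifluoromethanesulfonate, via silylphenol 13 (not isolated)
Conditions: DBU, Et2NH, MeCN, 40 °C; then PhNTf2, rt
Reagents that add atoms: N-phenylbis(trifluoromethanesulfonimide), O=S(=O)(N(c1ccccc1)S(=O)(=O)C(F)(F)F)C(F)(F)F
Why: E1cB cleavage of the N–H carbamate by DBU expels isopropyl isocyanate, which diethylamine traps as a urea, and the phenoxide of 13 is triflated in the same flask by PhNTf2, the aryl–silicon bond being untouched in the absence of fluoride.

Step 7
Reactants: 14 5-methoxy-2,2-dimethyl-7-(trimethylsilyl)-2H-chromen-6-yl trifluoromethanesulfonate; 15 4-methoxyphenylacetic acid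
Product: 18 1-(7-hydroxy-5-methoxy-2,2-dimethyl-2H-chromen-6-yl)-2-(4-methoxyphenyl)ethan-1-one, via 6,7-aryne 16 (not isolated), via C6 aryl anion 17 (not isolated)
Conditions: 14 (1.5 equiv), CsF (4 equiv), THF, 125 °C (sealed tube); aq. NH4Cl
Reagents that add atoms: none
Why: Fluoride attacks silicon at C7 and triflate leaves from C6 to give aryne 16; the cesium carboxylate of 15 adds through oxygen at C7, and aryl anion 17 attacks the neighbouring ester carbonyl through a four-membered transition state that collapses to the ortho-acyl phenoxide, protonated on work-up. The closest known reaction is the fluoride-induced insertion of arynes from ortho-silylaryl triflates into the C–O bond of carboxylic acids to give ortho-hydroxyaryl ketones, here applied to an aryne with the well-behaved 3-methoxybenzyne pattern. No ring is closed and no stereocentre is formed; the two new bonds are C7–O and C6–C(=O). The step needs oxygen attack at C7 rather than C6: the inductively withdrawing C5 methoxy distorts the aryne so that C7 is the more linear and more electrophilic terminus and the developing negative charge sits at C6 beside the methoxy, while the ring oxygen at C8a, meta to C7, should exert only a weak opposing effect. It also needs the acyl shift to outrun protonation of 17 to the simple aryl ester, which the aprotic medium, the excess of CsF and the high temperature are chosen to secure. The chromene alkene, both aryl ethers and the benzylic CH2 should be inert to fluoride.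

**Compound list**

1 | 2,4-dihydroxybenzaldehyde | O=Cc1ccc(O)cc1O | starting material
2 | 3-methylbut-2-enal | CC(C)=CC=O | starting material
3 | 2-hydroxy-3-(3-methylbut-2-en-1-ylidene)-4-oxocyclohexa-1,5-diene-1-carbaldehyde (quinone methide, not isolated) | O=CC1=C(O)C(=CC=C(C)C)C(=O)C=C1 | intermediate
4 | 5-hydroxy-2,2-dimethyl-2H-chromene-6-carbaldehyde | O=Cc1ccc2OC(C)(C)C=Cc2c1O | intermediate
5 | 5-methoxy-2,2-dimethyl-2H-chromene-6-carbaldehyde | COc1c(C=O)ccc2OC(C)(C)C=Cc12 | intermediate
6 | 5-methoxy-2,2-dimethyl-2H-chromen-6-yl formate (not isolated) | COc1c(OC=O)ccc2OC(C)(C)C=Cc12 | intermediate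
7 | 5-methoxy-2,2-dimethyl-2H-chromen-6-ol | COc1c(O)ccc2OC(C)(C)C=Cc12 | intermediate
8 | 5-methoxy-2,2-dimethyl-2H-chromen-6-yl N-isopropylcarbamate | COc1c(OC(=O)NC(C)C)ccc2OC(C)(C)C=Cc12 | intermediate
9 | 5-methoxy-2,2-dimethyl-2H-chromen-6-yl N-(tert-butyldimethylsilyl)-N-isopropylcarbamate (not isolated) | COc1c(OC(=O)N(C(C)C)[Si](C)(C)C(C)(C)C)ccc2OC(C)(C)C=Cc12 | intermediate
10 | C7-lithio derivative of 9 (not isolated) | COc1c(OC(=O)N(C(C)C)[Si](C)(C)C(C)(C)C)c([Li])cc2OC(C)(C)C=Cc12 | intermediate
11 | 5-methoxy-2,2-dimethyl-7-(trimethylsilyl)-2H-chromen-6-yl N-(tert-butyldimethylsilyl)-N-isopropylcarbamate (not isolated) | COc1c(OC(=O)N(C(C)C)[Si](C)(C)C(C)(C)C)c([Si](C)(C)C)cc2OC(C)(C)C=Cc12 | intermediate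
12 | 5-methoxy-2,2-dimethyl-7-(trimethylsilyl)-2H-chromen-6-yl N-isopropylcarbamate | COc1c(OC(=O)NC(C)C)c([Si](C)(C)C)cc2OC(C)(C)C=Cc12 | intermediate
13 | 5-methoxy-2,2-dimethyl-7-(trimethylsilyl)-2H-chromen-6-ol (formed as its DBU salt, not isolated) | COc1c(O)c([Si](C)(C)C)cc2OC(C)(C)C=Cc12 | intermediate
14 | 5-methoxy-2,2-dimethyl-7-(trimethylsilyl)-2H-chromen-6-yl trifluoromethanesulfonate | COc1c(OS(=O)(=O)C(F)(F)F)c([Si](C)(C)C)cc2OC(C)(C)C=Cc12 | intermediate
15 | 4-methoxyphenylacetic acid | COc1ccc(CC(=O)O)cc1 | starting material
16 | 6,7-didehydro-5-methoxy-2,2-dimethyl-2H-chromene (6,7-aryne, not isolated) | COC1=C2C=CC(C)(C)OC2=CC#C1 | intermediate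
17 | cesium salt of the C6 aryl anion of 5-methoxy-2,2-dimethyl-2H-chromen-7-yl (4-methoxyphenyl)acetate (not isolated) | [Cs+].COc1[c-]c(OC(=O)Cc3ccc(OC)cc3)cc2OC(C)(C)C=Cc12 | intermediate
18 | 1-(7-hydroxy-5-methoxy-2,2-dimethyl-2H-chromen-6-yl)-2-(4-methoxyphenyl)ethan-1-one | COc1ccc(CC(=O)c2c(O)cc3c(c2OC)C=CC(C)(C)O3)cc1 | target

**Step count**

Total step count: 7. Longest linear sequence: 7 steps (1 to 18).

**Steps most likely to fail**

1. Step 7. The aryl anion 17 may be protonated by bifluoride or unreacted acid before the acyl shift, so that only O-arylation of the acid occurs. A second aryne may also arylate the product phenoxide or its acidic benzylic CH2. The fallback sets out from 14 and comes back at 18. Aryne 16 is generated from 14 with CsF in DMF at rt, where it should undergo formal insertion into the C=O bond of the formamide with the same regiochemistry (oxygen at C7, carbon at C6). Aqueous work-up should then give 7-hydroxy-5-methoxy-2,2-dimethyl-2H-chromene-6-carbaldehyde F1. Addition of 4-methoxybenzylmagnesium chloride (3 equiv, THF, 0 °C; the first equivalent deprotonates the phenol) should give racemic 1-(7-hydroxy-5-methoxy-2,2-dimethyl-2H-chromen-6-yl)-2-(4-methoxyphenyl)ethan-1-ol F2. Oxidation of the ortho-hydroxybenzylic alcohol with activated MnO2 in CH2Cl2 at rt should give 18. This path has no competing proton source at the aryl anion stage and needs no acyl shift.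

2. Step 3. Under the acidic peroxide conditions the electron-rich chromene may add methanol across C3=C4 or dimerise, or the p-alkoxyphenol may be over-oxidised. The fallback sets out from 5 and comes back at 8; it removes the alkene before the oxidation and restores it afterwards.
   - Hydrogenation of 5 (H2 1 atm, Pd/C, Ph2S cat., EtOAc, rt) should saturate only C3=C4 and give 5-methoxy-2,2-dimethylchromane-6-carbaldehyde F3.
   - Baeyer–Villiger oxidation with mCPBA (CH2Cl2, 0 °C to rt) should give 5-methoxy-2,2-dimethylchroman-6-yl formate F4.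
   - K2CO3 in MeOH should cleave the formate to 5-methoxy-2,2-dimethylchroman-6-ol F5.
   - Carbamoylation as in step 4 (i-PrNCO, Et3N cat., CH2Cl2) should give 5-methoxy-2,2-dimethylchroman-6-yl N-isopropylcarbamate F6.
   - DDQ dehydrogenation (dioxane, reflux) by hydride abstraction from benzylic C4, which lies ortho to the C5 methoxy and the ring oxygen, should give chromene carbamate 8.

3. Step 5. Lithiation may occur at C8 beside the ring oxygen, n-BuLi may add to the styrenic C3=C4 bond, or the carbamoyl group may migrate to C7 by an anionic ortho-Fries shift. The fallback sets out from 7 and comes back at 14; it places the silicon by halogen–metal exchange instead of deprotonation.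
   - Amine-directed ortho-bromination of 7 (NBS, i-Pr2NH cat., CH2Cl2, –78 to 0 °C) should give 7-bromo-5-methoxy-2,2-dimethyl-2H-chromen-6-ol F7. C7 is the only free position ortho to the hydroxyl, and the phenol should react faster than the alkene.
   - O-Silylation with hexamethyldisilazane (THF, reflux) should give [(7-bromo-5-methoxy-2,2-dimethyl-2H-chromen-6-yl)oxy]trimethylsilane F8.
   - Bromine–lithium exchange with n-BuLi (THF, –100 °C) followed by 1,3 O-to-C silyl migration (retro-Brook rearrangement) should give the lithium salt of silylphenol 13, which is triflated in the same flask with Tf2O to give 14.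

**Further compounds**

F1 | step 7 | 7-hydroxy-5-methoxy-2,2-dimethyl-2H-chromene-6-carbaldehyde | COc1c(C=O)c(O)cc2OC(C)(C)C=Cc12
F2 | step 7 | 1-(7-hydroxy-5-methoxy-2,2-dimethyl-2H-chromen-6-yl)-2-(4-methoxyphenyl)ethan-1-ol (racemic) | COc1ccc(CC(O)c2c(O)cc3OC(C)(C)C=Cc3c2OC)cc1
F3 | step 3 | 5-methoxy-2,2-dimethylchromane-6-carbaldehyde | COc1c(C=O)ccc2OC(C)(C)CCc12
F4 | step 3 | 5-methoxy-2,2-dimethylchroman-6-yl formate | COc1c(OC=O)ccc2OC(C)(C)CCc12
F5 | step 3 | 5-methoxy-2,2-dimethylchroman-6-ol | COc1c(O)ccc2OC(C)(C)CCc12
F6 | step 3 | 5-methoxy-2,2-dimethylchroman-6-yl N-isopropylcarbamate | COc1c(OC(=O)NC(C)C)ccc2OC(C)(C)CCc12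
F7 | step 5 | 7-bromo-5-methoxy-2,2-dimethyl-2H-chromen-6-ol | COc1c(O)c(Br)cc2OC(C)(C)C=Cc12
F8 | step 5 | [(7-bromo-5-methoxy-2,2-dimethyl-2H-chromen-6-yl)oxy]trimethylsilane | COc1c(O[Si](C)(C)C)c(Br)cc2OC(C)(C)C=Cc12
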